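**Plan**
- **Cuts:** the three silyl ethers and the C5 methyl ether are unmasked last. Ring C is then cut at C2–C3 (together with C3–H), the diazo group at C3 is removed, and C4–C4a (ring A to the C4–C3–ring B unit) is cut. On ring B, the C5′–prenyl bond and the one-carbon homologation that supplies C4 are undone.
- **Enabling feature:** C2 of ring C is an unsubstituted CH2 bonded only to O1 and C3. It can therefore start as the methyl carbon of a ring A methoxy group ortho to the C4 carbonyl, in a 1,6-relationship to a carbene at C3.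
- **Forward order:** rings A and B are bought. Ring B is brominated, silylated, homologated and prenylated. Ring A is metalated between its two methoxy groups and added to the ring B aldehyde. Oxidation and diazo transfer follow, and ring C closes last.
- **Stereochemistry:** C3 (R) is the only stereocentre. It arises in the ring closure under control of a chiral dirhodium catalyst, and only base-free steps follow.

Key step: step 10

Assumption: the sense of induction of Rh2(S-PTAD)4 on this substrate cannot be derived from a closer analogue, so the (S)-catalyst is written for the 3R product; its equally available (R)-antipode would replace it if the opposite series should form.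

Step 1
Reactants: 1 2,3-dihydroxy-4-methoxybenzaldehyde
Product: 2 5-bromo-2,3-dihydroxy-4-methoxybenzaldehyde
Conditions: NBS (1.0 equiv), MeCN, 0 °C → rt
Reagents that add atoms: N-bromosuccinimide, O=C1CCC(=O)N1Br
Why: Electrophilic aromatic bromination: C5 is para to the 2-OH, ortho to the methoxy group and meta to the formyl group, while the only other free position, C6, is ortho to the deactivating formyl group, so bromine should enter at C5.

Step 2
Reactants: 2 5-bromo-2,3-dihydroxy-4-methoxybenzaldehyde
Product: 3 5-bromo-2,3-bis(tert-butyldimethylsilyloxy)-4-methoxybenzaldehyde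
Conditions: TBSCl (2.5 equiv), imidazole, DMF, rt
Reagents that add atoms: tert-butyldimethylsilyl chloride, CC(C)(C)[Si](C)(C)Cl
Why: Corey-type silylation of phenols; the bis-silyl ethers of this catechol aldehyde type tolerate ylides and cold organolithiums and carry no C–H bond next to oxygen, which matters in step 10.

Step 3
Reactants: 3 5-bromo-2,3-bis(tert-butyldimethylsilyloxy)-4-methoxybenzaldehyde
Product: 4 5-bromo-2,3-bis(tert-butyldimethylsilyloxy)-4-methoxy-β-methoxystyrene (E/Z mixture)
Conditions: MeOCH2PPh3Cl, KHMDS, THF, 0 °C; then 3, −78 → 0 °C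
Reagents that add atoms: (methoxymethyl)triphenylphosphonium chloride, COC[P+](c1ccccc1)(c1ccccc1)c1ccccc1.[Cl-]
Why: Wittig methoxymethylenation adds the future C4 carbon (the old formyl carbon becomes C3) and masks the homologous aldehyde as an enol ether that is inert to n-BuLi; the alkene geometry is irrelevant because both isomers converge in step 5.

Step 4
Reactants: 4 5-bromo-2,3-bis(tert-butyldimethylsilyloxy)-4-methoxy-β-methoxystyrene; 5 prenyl bromide (1-bromo-3-methylbut-2-ene)
Product: 7 2,3-bis(tert-butyldimethylsilyloxy)-4-methoxy-5-(3-methylbut-2-enyl)-β-methoxystyrene (E/Z mixture), via aryllithium 6 (not isolated)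
Conditions: n-BuLi, THF, −78 °C; CuBr·SMe2 (20 mol %), 5, −78 → 0 °C
Reagents that add atoms: prenyl bromide 5, CC(C)=CCBr
Why: Bromine–lithium exchange followed by copper-catalysed SN2 allylation of the aryl metal at the unhindered CH2 terminus of the allylic bromide gives the linear prenyl group, and because lithium sits between OMe and H no ortho silyloxy group is available for a retro-Brook shift.

Step 5
Reactants: 7 2,3-bis(tert-butyldimethylsilyloxy)-4-methoxy-5-(3-methylbut-2-enyl)-β-methoxystyrene
Product: 8 2-[2,3-bis(tert-butyldimethylsilyloxy)-4-methoxy-5-(3-methylbut-2-enyl)phenyl]acetaldehyde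
Conditions: 2 M aq HCl, THF, rt; used crude
Reagents that add atoms: water, O
Why: Acid-catalysed enol ether hydrolysis, in which the enol ether is protonated ahead of the trisubstituted alkene and aryl silyl ethers tolerate dilute aqueous acid, consistent with the routine acidic removal of acetal protecting groups from prenylated aryl ethers.

Step 6
Reactants: 9 3,5-dimethoxyphenol
Product: 10 (3,5-dimethoxyphenoxy)triisopropylsilane
Conditions: TIPSCl, imidazole, DMF, rt
Reagents that add atoms: triisopropylsilyl chloride, CC(C)[Si](Cl)(C(C)C)C(C)C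
Why: Silylation of a phenol; the bulky TIPS group resists attack by n-BuLi and shields both positions next to it, which leaves the site between the two methoxy groups for metalation.

Step 7
Reactants: 10 (3,5-dimethoxyphenoxy)triisopropylsilane; 8 2-[2,3-bis(tert-butyldimethylsilyloxy)-4-methoxy-5-(3-methylbut-2-enyl)phenyl]acetaldehyde
Product: 13 rac-1-[2,6-dimethoxy-4-(triisopropylsilyloxy)phenyl]-2-[2,3-bis(tert-butyldimethylsilyloxy)-4-methoxy-5-(3-methylbut-2-enyl)phenyl]ethanol, via aryllithium 11 (not isolated), via arylcerium dichloride 12 (not isolated)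
Conditions: 10, n-BuLi, THF, 0 °C → rt; anhydrous CeCl3, THF, −78 °C; 8, −78 °C; aq NH4Cl
Reagents that add atoms: none
Why: Directed ortho-metalation at the position flanked by two methoxy groups, transmetalation to the weakly basic organocerium reagent (Imamoto conditions) and 1,2-addition to the enolisable aldehyde form C4–C4a; the carbinol centre is racemic and is erased in step 8.

Step 8
Reactants: 13 rac-1-[2,6-dimethoxy-4-(triisopropylsilyloxy)phenyl]-2-[2,3-bis(tert-butyldimethylsilyloxy)-4-methoxy-5-(3-methylbut-2-enyl)phenyl]ethanol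
Product: 14 1-[2,6-dimethoxy-4-(triisopropylsilyloxy)phenyl]-2-[2,3-bis(tert-butyldimethylsilyloxy)-4-methoxy-5-(3-methylbut-2-enyl)phenyl]ethanone
Conditions: Dess–Martin periodinane, NaHCO3, CH2Cl2, 0 °C → rt
Reagents that add atoms: none
Why: Dess–Martin oxidation of a secondary benzylic alcohol under buffered conditions spares the silyl ethers, the alkene and the ionisation-prone electron-rich carbinol.

Step 9
Reactants: 14 1-[2,6-dimethoxy-4-(triisopropylsilyloxy)phenyl]-2-[2,3-bis(tert-butyldimethylsilyloxy)-4-methoxy-5-(3-methylbut-2-enyl)phenyl]ethanone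
Product: 15 2-diazo-1-[2,6-dimethoxy-4-(triisopropylsilyloxy)phenyl]-2-[2,3-bis(tert-butyldimethylsilyloxy)-4-methoxy-5-(3-methylbut-2-enyl)phenyl]ethanone
Conditions: p-ABSA, DBU, dry MeCN/THF, 0 °C → rt
Reagents that add atoms: 4-acetamidobenzenesulfonyl azide (p-ABSA), CC(=O)Nc1ccc(cc1)S(=O)(=O)N=[N+]=[N-]
Why: Regitz diazo transfer works directly because the methylene between aroyl and aryl groups is acidic enough for DBU, as in the standard preparation of aryldiazoacetates and α-aryl-α-diazoketones, and water is excluded so that DBU does not cleave the aryl silyl ethers.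

Step 10
Reactants: 15 2-diazo-1-[2,6-dimethoxy-4-(triisopropylsilyloxy)phenyl]-2-[2,3-bis(tert-butyldimethylsilyloxy)-4-methoxy-5-(3-methylbut-2-enyl)phenyl]ethanone
Product: 17 (3R)-3-[2,3-bis(tert-butyldimethylsilyloxy)-4-methoxy-5-(3-methylbut-2-enyl)phenyl]-5-methoxy-7-(triisopropylsilyloxy)chroman-4-one, via rhodium carbene 16 (not isolated)
Conditions: Rh2(S-PTAD)4 (1 mol %), 4 Å MS, CH2Cl2, 40 °C, syringe-pump addition of 15 (final ca. 0.01 M)
Reagents that add atoms: none
Why: Rhodium-carbene C–H insertion: the catalyst binds the diazo carbon of 15, N2 leaves, and the electrophilic aryl/acyl carbene 16 takes a C–H bond of an ortho-methoxy group through a concerted, hydride-like three-centre transition state in which C2–C3 and C3–H form together and the catalyst is released. The closest known reactions are the chiral Rh(II)-carboxylate-catalysed insertions of 2-alkoxyaryl α-diazoketones next to the ether oxygen, which give 3-substituted chroman-4-ones, and the enantioselective insertions of aryl-substituted rhodium carbenes into O–CH3 groups; the present case combines the two. Ring C closes in the 1,6-mode (C3, C4, C4a, C8a, O1, C2), the usual 1,5-mode being closed off because the fifth atom is the ether oxygen, whose ylide with the carbene should revert since methyl migrates poorly. C3 is the only new stereocentre and is controlled by the catalyst, whose phthalimido/adamantyl wall leaves one carbene face open to the incoming C–H bond; the product is released under neutral conditions, so the acidic C3–H is not exchanged. The step needs site selectivity for the methoxy C–H and chemoselectivity over the alkene: the two ortho-methoxy groups are equivalent and are held above and below the carbene by the twisted 2,6-disubstituted aroyl group, the 2′- and 3′-oxygens of ring B carry silyl groups without a C–H next to oxygen, and the 4′-methoxy (para) and prenyl (meta) groups cannot reach C3. Slow addition at high dilution keeps bimolecular cyclopropanation, azine formation and carbene dimerisation down.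

Step 11
Reactants: 17 (3R)-3-[2,3-bis(tert-butyldimethylsilyloxy)-4-methoxy-5-(3-methylbut-2-enyl)phenyl]-5-methoxy-7-(triisopropylsilyloxy)chroman-4-one
Product: 19 (3R)-3-[2,3-bis(tert-butyldimethylsilyloxy)-4-methoxy-5-(3-methylbut-2-enyl)phenyl]-5-hydroxy-7-(triisopropylsilyloxy)chroman-4-one, via dichloroboron chelate 18 (not isolated)
Conditions: BCl3 (1.5 equiv), CH2Cl2, −78 → −20 °C; cold pH 7 buffer
Reagents that add atoms: none
Why: Chelation-directed aryl methyl ether cleavage: BCl3 bridges the C4 carbonyl oxygen and the peri C5 methoxy oxygen in a six-membered chelate so that chloride removes only that methyl group, while the unchelated 4′-methoxy group and the silyl ethers are not activated at low temperature and the absence of base should keep C3 intact.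

Step 12
Reactants: 19 (3R)-3-[2,3-bis(tert-butyldimethylsilyloxy)-4-methoxy-5-(3-methylbut-2-enyl)phenyl]-5-hydroxy-7-(triisopropylsilyloxy)chroman-4-one
Product: 20 (3R)-5,7,2′,3′-tetrahydroxy-4′-methoxy-5′-(3-methylbut-2-enyl)isoflavanone (CNP0141716.1)
Conditions: Et3N·3HF, THF, 0 °C → rt, argon
Reagents that add atoms: none
Why: Fluoride-mediated desilylation with the slightly acidic reagent Et3N·3HF cleaves all three aryl silyl ethers without generating phenoxide or enolate, so the base-labile C3 centre and the air-sensitive catechol should be preserved.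

**Compound list**
1 | 2,3-dihydroxy-4-methoxybenzaldehyde | COc1ccc(C=O)c(O)c1O | starting material
2 | 5-bromo-2,3-dihydroxy-4-methoxybenzaldehyde | COc1c(Br)cc(C=O)c(O)c1O | intermediate
3 | 5-bromo-2,3-bis(tert-butyldimethylsilyloxy)-4-methoxybenzaldehyde | COc1c(Br)cc(C=O)c(O[Si](C)(C)C(C)(C)C)c1O[Si](C)(C)C(C)(C)C | intermediate
4 | 5-bromo-2,3-bis(tert-butyldimethylsilyloxy)-4-methoxy-β-methoxystyrene (E/Z mixture) | COC=Cc1cc(Br)c(OC)c(O[Si](C)(C)C(C)(C)C)c1O[Si](C)(C)C(C)(C)C | intermediate
5 | prenyl bromide | CC(C)=CCBr | starting material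
6 | aryllithium from 4 (Li at C5, not isolated) | [Li]c1cc(C=COC)c(O[Si](C)(C)C(C)(C)C)c(O[Si](C)(C)C(C)(C)C)c1OC | intermediate
7 | 2,3-bis(tert-butyldimethylsilyloxy)-4-methoxy-5-prenyl-β-methoxystyrene (E/Z mixture) | COC=Cc1cc(CC=C(C)C)c(OC)c(O[Si](C)(C)C(C)(C)C)c1O[Si](C)(C)C(C)(C)C | intermediate
8 | 2-[2,3-bis(tert-butyldimethylsilyloxy)-4-methoxy-5-prenylphenyl]acetaldehyde | O=CCc1cc(CC=C(C)C)c(OC)c(O[Si](C)(C)C(C)(C)C)c1O[Si](C)(C)C(C)(C)C | intermediate
9 | 3,5-dimethoxyphenol | COc1cc(O)cc(OC)c1 | starting material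
10 | (3,5-dimethoxyphenoxy)triisopropylsilane | COc1cc(O[Si](C(C)C)(C(C)C)C(C)C)cc(OC)c1 | intermediate
11 | 2,6-dimethoxy-4-(triisopropylsilyloxy)phenyllithium (not isolated) | COc1cc(O[Si](C(C)C)(C(C)C)C(C)C)cc(OC)c1[Li] | intermediate
12 | 2,6-dimethoxy-4-(triisopropylsilyloxy)phenylcerium dichloride (not isolated) | COc1cc(O[Si](C(C)C)(C(C)C)C(C)C)cc(OC)c1[Ce](Cl)Cl | intermediate
13 | racemic diarylethanol (ring A carbinol, ring B benzyl) | COc1cc(O[Si](C(C)C)(C(C)C)C(C)C)cc(OC)c1C(O)Cc1cc(CC=C(C)C)c(OC)c(O[Si](C)(C)C(C)(C)C)c1O[Si](C)(C)C(C)(C)C | intermediate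
14 | protected deoxybenzoin | COc1cc(O[Si](C(C)C)(C(C)C)C(C)C)cc(OC)c1C(=O)Cc1cc(CC=C(C)C)c(OC)c(O[Si](C)(C)C(C)(C)C)c1O[Si](C)(C)C(C)(C)C | intermediate
15 | α-aryl-α-diazoketone (key-step precursor) | COc1cc(O[Si](C(C)C)(C(C)C)C(C)C)cc(OC)c1C(=O)C(=[N+]=[N-])c1cc(CC=C(C)C)c(OC)c(O[Si](C)(C)C(C)(C)C)c1O[Si](C)(C)C(C)(C)C | intermediate
16 | rhodium carbene at C3 (only the carbene-bound Rh drawn, catalyst ligands omitted, not isolated) | COc1cc(O[Si](C(C)C)(C(C)C)C(C)C)cc(OC)c1C(=O)C(=[Rh])c1cc(CC=C(C)C)c(OC)c(O[Si](C)(C)C(C)(C)C)c1O[Si](C)(C)C(C)(C)C | intermediate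
17 | (3R)-5-O-methyl-7-O-TIPS-2′,3′-bis-O-TBS isoflavanone (key-step product) | COc1c(CC=C(C)C)cc([C@@H]2COc3cc(O[Si](C(C)C)(C(C)C)C(C)C)cc(OC)c3C2=O)c(O[Si](C)(C)C(C)(C)C)c1O[Si](C)(C)C(C)(C)C | intermediate
18 | (3R)-5-O-dichloroboryl chelate (not isolated) | COc1c(CC=C(C)C)cc([C@@H]2COc3cc(O[Si](C(C)C)(C(C)C)C(C)C)cc(OB(Cl)Cl)c3C2=O)c(O[Si](C)(C)C(C)(C)C)c1O[Si](C)(C)C(C)(C)C | intermediate
19 | (3R)-5-hydroxy-7-O-TIPS-2′,3′-bis-O-TBS isoflavanone | COc1c(CC=C(C)C)cc([C@@H]2COc3cc(O[Si](C(C)C)(C(C)C)C(C)C)cc(O)c3C2=O)c(O[Si](C)(C)C(C)(C)C)c1O[Si](C)(C)C(C)(C)C | intermediate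
20 | (3R)-5,7,2′,3′-tetrahydroxy-4′-methoxy-5′-prenylisoflavanone (CNP0141716.1) | COc1c(CC=C(C)C)cc([C@@H]2COc3cc(O)cc(O)c3C2=O)c(O)c1O | target

**Step count**
- Total step count: 12.
- Longest linear sequence: 11 (steps 1–5 and 7–12, from 1).

**Steps most likely to fail**

**Step 10.**
- What may go wrong: the methoxy oxygen lone pair, rather than a methyl C–H bond, may capture the carbene, and the resulting five-membered oxonium ylide may collapse by methyl migration or methyl loss. Wolff-type rearrangement or carbene dimerisation may also compete. Facial discrimination may be weak because the ortho-silyloxy group twists ring B out of conjugation with the carbene.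
- Fallback: it sets out from 14 and comes back at 17, building ring C through oxygen and setting C3 by reduction. One ortho methyl ether of 14 is removed by chelation-directed cleavage (BCl3, CH2Cl2, −78 °C) to give the 2-hydroxy-6-methoxy deoxybenzoin F1. Condensation with DMF dimethyl acetal (toluene, 80 °C) supplies C2 and closes the isoflavone F2.
- Noyori-type asymmetric transfer hydrogenation with RuCl[(R,R)-TsDPEN](p-cymene) and HCO2H/Et3N reduces the enone C=C. It then reduces the ketone with dynamic kinetic resolution of the labile C3 centre. By the usual aryl ketone rule this should deliver the cis-(3R,4R)-isoflavan-4-ol F3, and the isolated prenyl alkene is not touched.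
- Dess–Martin oxidation of F3 under neutral conditions returns the ketone 17.

**Step 11.**
- What may go wrong: enolisation of the boron-bound ketone may erode the C3 configuration. Hydrogen chloride may also add to the prenyl double bond during cleavage or quench.
- Fallback: it sets out from 14 and comes back at 20, moving the ether cleavage ahead of the stereocentre. The same chelation-directed cleavage is run on achiral 14 to give the monophenol F1 described above. That phenol is silylated (TBSOTf, 2,6-lutidine, CH2Cl2) to the tetrasilyl deoxybenzoin F4.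
- Diazo transfer as in step 9 gives the diazoketone F5. The rhodium-catalysed insertion of step 10, now into the single remaining ortho-methoxy group, gives the (3R)-tetrasilyl isoflavanone F6.
- One treatment with Et3N·3HF then leads directly to 20, so no Lewis acid meets the stereocentre.

**Step 7.**
- What may go wrong: the aryl metal may enolise the arylacetaldehyde, the aldehyde may undergo self-aldol reaction, or the 2′-silyl group may migrate to the newly formed alkoxide.
- Fallback: it sets out from 8 and 11 and comes back at 14, bypassing 13 and step 8 by a non-basic acylation. Pinnick oxidation of 8 (NaClO2, NaH2PO4, 2-methyl-2-butene, t-BuOH/H2O) gives the arylacetic acid F7. The neutral Ghosez reagent (1-chloro-N,N,2-trimethylpropenylamine, CH2Cl2, 0 °C) converts it into the arylacetyl chloride F8.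
- Aryllithium 11 is transmetalated with ZnCl2 to the arylzinc chloride F9. Negishi acylation (Pd(PPh3)4 cat., THF, rt) joins F8 and F9 to the ketone 14.

**Further compounds**
F1 | step 10 | 1-[2-hydroxy-6-methoxy-4-(triisopropylsilyloxy)phenyl]-2-[2,3-bis(tert-butyldimethylsilyloxy)-4-methoxy-5-prenylphenyl]ethanone | COc1cc(O[Si](C(C)C)(C(C)C)C(C)C)cc(O)c1C(=O)Cc1cc(CC=C(C)C)c(OC)c(O[Si](C)(C)C(C)(C)C)c1O[Si](C)(C)C(C)(C)C
F2 | step 10 | 5,4′-dimethoxy-7-(triisopropylsilyloxy)-2′,3′-bis(tert-butyldimethylsilyloxy)-5′-prenylisoflavone | COc1c(CC=C(C)C)cc(C2=COc3cc(O[Si](C(C)C)(C(C)C)C(C)C)cc(OC)c3C2=O)c(O[Si](C)(C)C(C)(C)C)c1O[Si](C)(C)C(C)(C)C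
F3 | step 10 | (3R,4R)-cis-5,4′-dimethoxy-7-(triisopropylsilyloxy)-2′,3′-bis(tert-butyldimethylsilyloxy)-5′-prenylisoflavan-4-ol | COc1c(CC=C(C)C)cc([C@@H]2COc3cc(O[Si](C(C)C)(C(C)C)C(C)C)cc(OC)c3[C@@H]2O)c(O[Si](C)(C)C(C)(C)C)c1O[Si](C)(C)C(C)(C)C
F4 | step 11 | 1-[2-(tert-butyldimethylsilyloxy)-6-methoxy-4-(triisopropylsilyloxy)phenyl]-2-[2,3-bis(tert-butyldimethylsilyloxy)-4-methoxy-5-prenylphenyl]ethanone | COc1cc(O[Si](C(C)C)(C(C)C)C(C)C)cc(O[Si](C)(C)C(C)(C)C)c1C(=O)Cc1cc(CC=C(C)C)c(OC)c(O[Si](C)(C)C(C)(C)C)c1O[Si](C)(C)C(C)(C)C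
F5 | step 11 | 2-diazo derivative of F4 | COc1cc(O[Si](C(C)C)(C(C)C)C(C)C)cc(O[Si](C)(C)C(C)(C)C)c1C(=O)C(=[N+]=[N-])c1cc(CC=C(C)C)c(OC)c(O[Si](C)(C)C(C)(C)C)c1O[Si](C)(C)C(C)(C)C
F6 | step 11 | (3R)-5,2′,3′-tris-O-TBS-7-O-TIPS-4′-methoxy-5′-prenylisoflavanone | COc1c(CC=C(C)C)cc([C@@H]2COc3cc(O[Si](C(C)C)(C(C)C)C(C)C)cc(O[Si](C)(C)C(C)(C)C)c3C2=O)c(O[Si](C)(C)C(C)(C)C)c1O[Si](C)(C)C(C)(C)C
F7 | step 7 | 2-[2,3-bis(tert-butyldimethylsilyloxy)-4-methoxy-5-prenylphenyl]acetic acid | OC(=O)Cc1cc(CC=C(C)C)c(OC)c(O[Si](C)(C)C(C)(C)C)c1O[Si](C)(C)C(C)(C)C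
F8 | step 7 | 2-[2,3-bis(tert-butyldimethylsilyloxy)-4-methoxy-5-prenylphenyl]acetyl chloride | ClC(=O)Cc1cc(CC=C(C)C)c(OC)c(O[Si](C)(C)C(C)(C)C)c1O[Si](C)(C)C(C)(C)C
F9 | step 7 | 2,6-dimethoxy-4-(triisopropylsilyloxy)phenylzinc chloride | COc1cc(O[Si](C(C)C)(C(C)C)C(C)C)cc(OC)c1[Zn]Cl
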